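Sub and Prd together, bound forms counted, stay at the Sub charged, since the overall step turns one into the other. So I read each flask by its remainder: the fraction of its Sub charge that is not Prd at the last reading.

| flask | Sub | Rgt | Cat | time |
|---|---|---|---|---|
| amber | 0.400 M | 1.20 M | 0.0320 M |  |
| ochre | 0.160 M | 0.960 M | 0.0320 M |  |
| blue | 0.400 M | 1.20 M | 0.0960 M |  |
| teal | 0.600 M | 1.20 M | 0.0320 M |  |
| grey | 0.830 M | 1.20 M | 0.0320 M | 40 min |

| run | time / min | [Prd] / M |
|---|---|---|
| amber run | 1.6 | 0.0016 |
| amber run | 2.5 | 0 |
| amber run | 4.0 | 0.0035 |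
| amber run | 6.4 | 0.0133 |
| amber run | 10 | 0.0311 |
| amber run | 16 | 0.0915 |
| amber run | 25 | 0.2176 |
| amber run | 40 | 0.3586 |
| ochre run | 1.6 | 0 |
| ochre run | 2.5 | 0.0010 |
| ochre run | 4.0 | 0.0025 |
| ochre run | 6.4 | 0.0048 |
| ochre run | 10 | 0.0127 |
| ochre run | 16 | 0.0308 |
| ochre run | 25 | 0.0687 |
| ochre run | 40 | 0.1232 |
| blue run | 1.6 | 0.0012 |
| blue run | 2.5 | 0.0041 |
| blue run | 4.0 | 0.0122 |
| blue run | 6.4 | 0.0335 |
| blue run | 10 | 0.0846 |
| blue run | 16 | 0.1965 |
| blue run | 25 | 0.3292 |
| blue run | 40 | 0.3928 |
| teal run | 1.6 | 0.0011 |
| teal run | 2.5 | 0.0017 |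
| teal run | 4.0 | 0.0065 |
| teal run | 6.4 | 0.0164 |
| teal run | 10 | 0.0429 |
| teal run | 16 | 0.1455 |
| teal run | 25 | 0.3630 |
| teal run | 40 | 0.5486 |

(scatter of a reading: 0.001 M)

- Overall: Sub + Rgt -> Prd, with Cat as catalyst.
- Constant volume, constant temperature.
- A reading of a species includes what of it is bound.
- "The second partner" is Rgt.
- An order is taken over about fifteen percent of the charge, up and down.

* order of the initial rate in [Cat], near the charge of the amber run, the rate being that where two percent of its Sub are Prd
* order of the initial rate in [Sub], near the charge of the amber run, the rate being that where two percent of its Sub are Prd (one fixed amount of Prd, the same in the runs compared)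
* the ochre run starts with 0.240 M less of Sub and of Rgt than the amber run, and with no Prd. Compared where both hold the same amount of Sub, once fifteen percent of what the ochre run was charged with has turned into Prd, is the ochre run faster, slower or alike (within a tenth)?
* Prd in the grey run at 40 min, as a share of the Sub charged

I turn the settings one at a time, starting with Cat. By hand, a rate in step with Cat would bring blue, at 3.00 times amber's Cat, to amber's final remainder in 13.3 min. But blue at 25 min still shows a remainder of 17.7 %, more than amber's 10.4 % at 40 min, so Cat shortens the run by less than that factor.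

Next comes Sub. By hand, a rate in step with Sub would give teal 1.50 times amber's early Prd. The readings at 6.4 min give 0.0164 M in teal against 0.0133 M in amber, a ratio of 1.23. Yet the remainder still falls, to 8.57 % in teal at 40 min.

Last is Rgt. Ochre has 0.800 of amber's Rgt and 0.400 of its Sub, so a rate in step with both would give ochre 0.320 of amber's early Prd. The readings at 6.4 min give a ratio of 0.361, and ochre's remainder at 40 min reads 23.0 %.

Grey keeps the Rgt and Cat of amber and teal and moves Sub, so those two runs serve it. From amber to teal the logarithm of the remainder falls by 0.946 L mol⁻¹ of Sub charged. This is the remainder slope, a reading that holds Rgt, Cat and the time fixed. In grey Sub is the limiting reagent, and I reckon the small remainder as the correction rather than the large share made. Carried on from teal, the slope gives grey a remainder of 6.89 % at 40 min, so my share of Prd is 93.1 %.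

The forecast gives orders of 0.45 in Cat and 0.36 in Sub, ochre slower, and 89 % for grey, lower than my figure, on the ground that “rate rises with Prd”.

The flask gives orders of 0.42 in Cat and 0.30 in Sub, ochre slower, and 92.7 % for grey, by these steps:

    Z + Sub ⇌ Cat.Sub, settled at all times (25.40 L mol⁻¹)
    Cat.Sub + Rgt → Prd + Z (0.2244 L mol⁻¹ min⁻¹)
    Cat + Rgt → Z + Rgt (0.05202 L mol⁻¹ min⁻¹)
    Sub + Rgt + Prd → 2 Prd (0.2730 L² mol⁻² min⁻¹)

Grey's remainder is 7.28 %, which is 0.39 percentage points above what the remainder slope gave. Where ochre and amber hold the same Sub, ochre's rate is 0.27 of amber's. Taken down from amber to ochre's Sub charge, the slope gives a remainder of 13.0 %, and ochre, which also holds less Rgt than amber, reads 23.0 %.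

(The numbers in the tables are calculated from invented constants; scatter was added.)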